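(All runs were computed from invented constants, and the scatter is random.)

Larch is a slow flask: at 50.0 min it held 5.8% of the substrate charged as mono adduct, and at 120 min it held 9.7%.

| setting | larch | ash | oak | teal | green | grey |
|---|---|---|---|---|---|---|
| substrate | 0.050 M | 0.050 M | 0.050 M | 0.050 M | 0.050 M | 0.050 M |
| reagent | 0.027 M | 0.064 M | 0.17 M | 0.0250 M | 0.150 M | 0.0600 M |
| remark | run made earlier | run made earlier | run made earlier |  |  |  |
| time |  |  |  | 4.0 h | 4.0 h | 4.0 h |

| run | time / min | mono adduct / % |
|---|---|---|
| larch | 25.0 | 3.1 |
| larch | 50.0 | 5.8 |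
| larch | 80.0 | 9.0 |
| larch | 90.0 | 6.7 |
| larch | 120 | 9.7 |
| ash | 25.0 | 6.6 |
| ash | 50.0 | 12.9 |
| ash | 80.0 | 15.4 |
| ash | 90.0 | 18.3 |
| ash | 120 | 18.0 |
| oak | 10.0 | 8.3 |
| oak | 30.0 | 17.4 |
| oak | 60.0 | 23.8 |
| oak | 80.0 | 26.5 |
| oak | 120 | 26.9 |

(standard deviation of a reading: 1 percentage point)

1. which of these holds the largest part of the substrate at the end of teal (other mono adduct / double product / mono adduct / substrate)
2. which of these holds the largest part of the substrate at the end of green (other mono adduct / double product / mono adduct / substrate)
3. which of these holds the largest part of the substrate at the end of grey (other mono adduct / double product / mono adduct / substrate)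
4. mono adduct at the end of teal, in percent of the substrate charged

Teal is charged nearly like larch, so we read teal from larch. The early gain follows the reagent: the ash reading at 50.0 min is 2.22 times the larch one, on 2.37 times the reagent. Larch gained 0.0696 h⁻¹ of the charge up to 50.0 min, then 0.0334 h⁻¹. The middles of these two stretches lie 60.0 min apart. We freeze one quantity, the halving time of the making, the time in which the hourly gain falls by half. This is a rough, empirical step: larch starts with 0.050 M of substrate and 0.027 M of reagent, and both of them fall as it runs.

halving time = 0.945 h

It is a reading, carrying the scatter of 1 percentage point.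

Our first way starts from the early gain. Run back to the start, the gain is 0.0945 h⁻¹, and a gain that keeps halving sums to:

whole making in larch = 0.0945 h⁻¹ × 0.945 h ÷ 0.693 = 12.9%

Teal has 0.926 of the larch reagent, and with the halving time frozen we reckon it to have done 0.947 of its making by 4.0 h:

teal = 12.9% × 0.926 × 0.947 = 11.3%

Our second way takes the last larch reading as final:

teal = 9.7% × 0.926 = 8.98%

The second way gives less than the first, and it is the one that cheats: with the halving time frozen, we reckon larch to have 0.231 of its making still ahead at 120 min. Corrected for that, and for the part of teal's making still ahead at 4.0 h, it gives 11.1%. We commit to that figure.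

The forecast, reached by another road, gives 11.5% for teal. It names substrate as the largest holder in teal, other mono adduct in green and other mono adduct in grey, and it holds that “the mono adduct reacts on only slowly”.

Teal ends at 11.6% mono adduct.

    substrate + reagent → mono adduct + by-product (k = 0.00100 L mol⁻¹ s⁻¹)
    substrate + reagent → other mono adduct + by-product (k = 6.60 × 10⁻⁴ L mol⁻¹ s⁻¹)
    reagent + mono adduct → double product + by-product (k = 5.50 × 10⁻⁴ L mol⁻¹ s⁻¹)
    reagent + other mono adduct → double product + by-product (k = 0.00110 L mol⁻¹ s⁻¹)
    mono adduct ⇌ isomer of the product (K = 0.480, k = 6.30 × 10⁻⁵ s⁻¹)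
    2 reagent → self-condensation product (k = 2.70 × 10⁻⁴ L mol⁻¹ s⁻¹)
    substrate ⇌ dormant form (K = 0.770, k = 2.00 × 10⁻⁵ s⁻¹)

At 4.00 h teal still makes mono adduct 1.74 times faster than it uses it up, each step taken net. With the halving time of 0.945 h held frozen, a flask like teal but with 0.010 M of reagent reckons to 4.52%, and that flask stands at 5.37%.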